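The side chain is cut between its first methylene (C1', on C3 of the quinone ring) and the vinylic carbon C2'. The key step exploits the C1'H2–C2'H=C3'(CH3) unit: the (E)-trisubstituted alkene and its methyl are not carried in a fragment but made in the coupling flask. The terminal alkyne (6R,10R)-6,10,14-trimethylpentadec-1-yne, obtained by degrading natural phytol, undergoes zirconium-catalysed syn-methylalumination, and the resulting (E)-alkenylalane is coupled under zerovalent nickel catalysis with 2-(chloromethyl)-3-methyl-1,4-naphthoquinone. One operation thus adds the C3' methyl, fixes the E geometry and joins the unprotected quinone to the C18 chain; both stereocentres come from the chiral pool.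

Key step: step 4

Assumption: natural, chlorophyll-derived phytol of (7R,11R) configuration is taken as the commercial source of both stereocentres; the geometry of its double bond does not matter because that bond is cleaved in step 1.

Step 1
Reactants: 1 natural phytol, (2E,7R,11R)-3,7,11,15-tetramethylhexadec-2-en-1-ol
Product: 2 (6R,10R)-6,10,14-trimethylpentadecan-2-one
Conditions: O3, CH2Cl2/MeOH, −78 °C; then Me2S, −78 °C → rt
Reagents that add atoms: ozone, [O-][O+]=O
Why: Ozonolysis (Criegee mechanism) with reductive work-up cleaves the only C=C bond of 1 into the methyl ketone and glycolaldehyde, and the two methyl-bearing stereocentres, remote from the reacting carbons, pass unchanged into 2 as C6 and C10.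

Step 2
Reactants: 2 (6R,10R)-6,10,14-trimethylpentadecan-2-one
Product: 4 (6R,10R)-6,10,14-trimethylpentadec-1-yne, via enol diethyl phosphate 3 (not isolated)
Conditions: LiN(iPr)2 (1.1 equiv, commercial solution), THF, −78 °C; ClP(O)(OEt)2, −78 °C → rt; then LiN(iPr)2 (2.3 equiv), THF, −78 °C → rt; H2O
Reagents that add atoms: none
Why: Methyl ketone-to-terminal alkyne conversion through an enol phosphate: the hindered amide base should deprotonate the methyl group under kinetic control, ClP(O)(OEt)2 traps the enolate on oxygen as 3, and excess base eliminates diethyl phosphate and holds the product as its acetylide until work-up, with no stereocentre near the reacting carbons.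

Step 3
Reactants: 5 menadione, 2-methylnaphthalene-1,4-dione
Product: 6 2-(chloromethyl)-3-methylnaphthalene-1,4-dione
Conditions: aq. HCHO (37%), HCl (gas), AcOH, rt
Reagents that add atoms: formaldehyde, C=O; hydrogen chloride, Cl
Why: Blanc-type chloromethylation at C3, the only unsubstituted position of the quinone ring: acid-promoted hydroxymethylation by formaldehyde is followed by conversion of the activated alcohol into the chloride by HCl, a transformation known for menadione.

Step 4
Reactants: 4 (6R,10R)-6,10,14-trimethylpentadec-1-yne; 6 2-(chloromethyl)-3-methylnaphthalene-1,4-dione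
Product: 8 phylloquinone [2-methyl-3-((2E,7R,11R)-3,7,11,15-tetramethylhexadec-2-en-1-yl)naphthalene-1,4-dione], via alkenyldimethylalane 7 (not isolated)
Conditions: AlMe3 (2 equiv), Cp2ZrCl2 (25 mol %), ClCH2CH2Cl, 0 °C → rt; volatiles and excess AlMe3 removed in vacuo, hexane extraction; then 6, NiCl2(PPh3)2 (5 mol %) pre-reduced with n-BuLi (10 mol %) to zerovalent nickel, THF, −78 °C → 0 °C
Reagents that add atoms: trimethylaluminium, C[Al](C)C
Why: Cp2ZrCl2-catalysed syn-methylalumination (Negishi carboalumination) of the terminal alkyne 4 places the methyl group on the internal carbon and aluminium on the terminal carbon, giving the (E)-2-methylalk-1-enylalane 7. After removal of free AlMe3, zerovalent nickel inserts into the activated C–Cl bond of 6, the alkenyl group passes from aluminium to nickel with retention of geometry, and reductive elimination forms the C(sp3)–C(sp2) bond between the quinone-bound methylene and the vinylic carbon. The closest known reaction type is the nickel-catalysed Negishi-type cross-coupling of alkenylalanes with benzylic chlorides and chloromethylquinones, as applied to ubiquinones and K vitamins. No ring is closed and no stereocentre is formed; the only stereochemical element created, the E double bond, is fixed by the syn addition and the stereoretentive transmetalation, while the two methyl-bearing stereocentres lie far from the reacting atoms. The step needs regioselective methylmetalation (aluminium at the unsubstituted alkyne terminus for steric reasons) and chemoselective coupling at the C–Cl bond over carbonyl addition or reduction of the quinone, which fast oxidative addition at low temperature and the low nucleophilicity of the alkenylalane in the absence of free AlMe3 should secure.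

Compound list
1 | natural phytol, (2E,7R,11R)-3,7,11,15-tetramethylhexadec-2-en-1-ol | OC/C=C(\C)CCC[C@H](C)CCC[C@H](C)CCCC(C)C | starting material
2 | (6R,10R)-6,10,14-trimethylpentadecan-2-one | CC(=O)CCC[C@H](C)CCC[C@H](C)CCCC(C)C | intermediate
3 | diethyl (6R,10R)-6,10,14-trimethylpentadec-1-en-2-yl phosphate (enol diethyl phosphate, formed in the flask and not isolated) | C=C(CCC[C@H](C)CCC[C@H](C)CCCC(C)C)OP(=O)(OCC)OCC | intermediate
4 | (6R,10R)-6,10,14-trimethylpentadec-1-yne | C#CCCC[C@H](C)CCC[C@H](C)CCCC(C)C | intermediate
5 | menadione, 2-methylnaphthalene-1,4-dione | CC1=CC(=O)c2ccccc2C1=O | starting material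
6 | 2-(chloromethyl)-3-methylnaphthalene-1,4-dione | CC1=C(CCl)C(=O)c2ccccc2C1=O | intermediate
7 | dimethyl[(1E,6R,10R)-2,6,10,14-tetramethylpentadec-1-en-1-yl]alane (alkenyldimethylalane, formed in the flask and not isolated) | C[Al](C)/C=C(\C)CCC[C@H](C)CCC[C@H](C)CCCC(C)C | intermediate
8 | phylloquinone, 2-methyl-3-[(2E,7R,11R)-3,7,11,15-tetramethylhexadec-2-en-1-yl]naphthalene-1,4-dione | CC1=C(C/C=C(\C)CCC[C@H](C)CCC[C@H](C)CCCC(C)C)C(=O)c2ccccc2C1=O | target

Total step count: 4
Longest linear sequence: 3 steps (steps 1, 2 and 4)

Steps most likely to fail

1. Step 4. What may go wrong: electron transfer from the alkenylalane or from low-valent nickel to the unprotected quinone (reduction to the hydroquinone, reductive homocoupling at the chloromethyl carbon), 1,2-addition to a quinone carbonyl, or methyl transfer from residual AlMe3 instead of alkenyl transfer. The fallback sets out from 5 and forms the same bond on a masked, non-reducible arene. Reduction of 5 (Na2S2O4, EtOAc/H2O) should give 2-methylnaphthalene-1,4-diol F1. O-Methylation (Me2SO4, K2CO3, acetone, reflux) should give 1,4-dimethoxy-2-methylnaphthalene F2. Chloromethylation ((CH2O)n, conc. HCl, AcOH) should give 2-(chloromethyl)-1,4-dimethoxy-3-methylnaphthalene F3. Coupling of F3 with alane 7, generated from 4 as in step 4 (zerovalent nickel from NiCl2(PPh3)2/n-BuLi, THF), should give 1,4-dimethoxy-2-methyl-3-[(2E,7R,11R)-3,7,11,15-tetramethylhexadec-2-en-1-yl]naphthalene F4. Oxidative demethylation with (NH4)2Ce(NO3)6 (MeCN/H2O, 0 °C) returns to the route at 8.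

2. Step 2. What may go wrong: incomplete regiocontrol in the kinetic enolisation (deprotonation at the C3 methylene instead of the methyl group), which after elimination would lead to internal alkyne or allene contaminants, and incomplete elimination of the enol phosphate. The fallback sets out from 2 and lets migratory aptitude, not enolate regiochemistry, decide which side of the carbonyl reacts. Baeyer–Villiger oxidation (CF3CO3H from (CF3CO)2O and urea·H2O2, Na2HPO4, CH2Cl2, 0 °C → rt; primary alkyl migrates in preference to methyl) should give (4R,8R)-4,8,12-trimethyltridecyl acetate F5. Methanolysis (K2CO3, MeOH) should give (4R,8R)-4,8,12-trimethyltridecan-1-ol F6. Sulfonylation (TsCl, pyridine, 0 °C) should give (4R,8R)-4,8,12-trimethyltridecyl 4-methylbenzenesulfonate F7. Displacement with LiC≡CH·H2NCH2CH2NH2 (DMSO, rt) returns to the route at 4.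

3. Step 3. What may go wrong: addition of HCl across the quinone C2=C3 bond, and onward reaction of the activated chloride (hydrolysis, condensation with a second quinone unit), which would erode the chloromethylation. The fallback sets out from 5 and brings in the carbon as a methyl group that is then functionalised by a radical process. Silver-catalysed persulfate decarboxylative methylation (AcOH, AgNO3 cat., (NH4)2S2O8, MeCN/H2O, 70 °C; Minisci-type addition of a methyl radical at C3) should give 2,3-dimethylnaphthalene-1,4-dione F8. Wohl–Ziegler bromination (N-bromosuccinimide 1 equiv, dibenzoyl peroxide cat., PhCF3, reflux) should give 2-(bromomethyl)-3-methylnaphthalene-1,4-dione F9. Finkelstein-type halide exchange (LiCl, acetone, rt) returns to the route at 6.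

Further compounds
F1 | step 4 | 2-methylnaphthalene-1,4-diol | Cc1cc(O)c2ccccc2c1O
F2 | step 4 | 1,4-dimethoxy-2-methylnaphthalene | COc1cc(C)c(OC)c2ccccc12
F3 | step 4 | 2-(chloromethyl)-1,4-dimethoxy-3-methylnaphthalene | COc1c(C)c(CCl)c(OC)c2ccccc12
F4 | step 4 | 1,4-dimethoxy-2-methyl-3-[(2E,7R,11R)-3,7,11,15-tetramethylhexadec-2-en-1-yl]naphthalene | COc1c(C)c(C/C=C(\C)CCC[C@H](C)CCC[C@H](C)CCCC(C)C)c(OC)c2ccccc12
F5 | step 2 | (4R,8R)-4,8,12-trimethyltridecyl acetate | CC(=O)OCCC[C@H](C)CCC[C@H](C)CCCC(C)C
F6 | step 2 | (4R,8R)-4,8,12-trimethyltridecan-1-ol | OCCC[C@H](C)CCC[C@H](C)CCCC(C)C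
F7 | step 2 | (4R,8R)-4,8,12-trimethyltridecyl 4-methylbenzenesulfonate | Cc1ccc(cc1)S(=O)(=O)OCCC[C@H](C)CCC[C@H](C)CCCC(C)C
F8 | step 3 | 2,3-dimethylnaphthalene-1,4-dione | CC1=C(C)C(=O)c2ccccc2C1=O
F9 | step 3 | 2-(bromomethyl)-3-methylnaphthalene-1,4-dione | CC1=C(CBr)C(=O)c2ccccc2C1=O
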